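**Strategy.** The route rests on cutting the C7=C8 trisubstituted olefin, the only C=C inside the fourteen-membered carbocycle (C1–C14), flanked only by the C6 and C9 methylenes. Ring-closing metathesis of seco-diene 23 joins the C7 vinyl and C8 isopropenyl termini, closes the macrocycle last and gives the target directly. The cis-fused α-methylene-γ-lactone (C1/C14), the C3–C4 epoxide, the C13 acetate and all six stereocentres are already in place. The seco-diene is a two-armed butyrolactone, made by an indium-mediated, chelation-controlled allylation–lactonisation of an α-hydroxy aldehyde (C8–C14) with a 2-(bromomethyl)acrylate (C1–C7, C15–C17).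

Key step: step 13

Remark (numbering): cembrane numbering is used. C1 is the lactone β-carbon and C14 the lactone O–CH; C15, C16 and C17 are the lactone α-carbon, carbonyl and exocyclic CH2; C3–C4 is the epoxide, C7=C8 the olefin, C12 the methyl-bearing carbon and C13 the acetoxy carbon.

Remark (assumption): in step 1 the Josiphos enantiomer that gives the 3S ester is taken; both enantiomers are commercial.

**Step 1**
Reactants: 1 5-bromo-2-methylpent-1-ene; 2 methyl (E)-but-2-enoate
Product: 4 methyl (3S)-3,7-dimethyloct-7-enoate, via Grignard reagent 3 (not isolated)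
Conditions: Mg, Et2O; then 2, CuBr·SMe2 (5 mol%), Josiphos [1-(2-diphenylphosphinoferrocenyl)ethyldicyclohexylphosphine] (6 mol%), t-BuOMe, −75 °C; 1 M HCl
Reagents that add atoms: none
Why: Copper-catalysed asymmetric conjugate addition of a Grignard reagent to an (E)-enoate; the chiral CuBr–Josiphos complex adds the alkyl group to one enantiotopic face of the crotonate and so sets C12 (3S in 4), while the 1,1-disubstituted olefin is a spectator.

**Step 2**
Reactants: 4 methyl (3S)-3,7-dimethyloct-7-enoate
Product: 5 (3S)-3,7-dimethyloct-7-enal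
Conditions: DIBAL-H (iBu2AlH), CH2Cl2, −78 °C; potassium sodium tartrate (aq.)
Reagents that add atoms: none
Why: Partial reduction of the ester; at −78 °C the aluminium hemiacetal survives until work-up, so the aldehyde should form without over-reduction and the β-stereocentre is untouched.

**Step 3**
Reactants: 5 (3S)-3,7-dimethyloct-7-enal
Product: 7 (2R,3S)-3,7-dimethyl-2-[(phenylamino)oxy]oct-7-en-1-ol, via α-aminooxy aldehyde 6 (not isolated)
Conditions: L-proline (20 mol%), PhNO, DMSO, rt; then NaBH4, EtOH, 0 °C
Reagents that add atoms: nitrosobenzene, O=Nc1ccccc1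
Why: Proline-catalysed α-aminoxylation (O-selective nitroso aldol through the enamine); the acid-directed approach of nitrosobenzene to the L-proline enamine sets C13 (2R) under catalyst control, syn to the C12 methyl, and in situ borohydride reduction secures the labile α-oxy aldehyde.

**Step 4**
Reactants: 7 (2R,3S)-3,7-dimethyl-2-[(phenylamino)oxy]oct-7-en-1-ol
Product: 8 (2R,3S)-3,7-dimethyloct-7-ene-1,2-diol
Conditions: Zn dust, AcOH/THF, rt
Reagents that add atoms: none
Why: Reductive cleavage of the weak N–O bond by zinc in acetic acid; the C–O bond, both stereocentres and the olefin are not affected.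

**Step 5**
Reactants: 8 (2R,3S)-3,7-dimethyloct-7-ene-1,2-diol
Product: 9 (2R,3S)-2-hydroxy-3,7-dimethyloct-7-enal
Conditions: TEMPO (10 mol%), NCS, Bu4NCl (10 mol%), CH2Cl2/aq. NaHCO3–K2CO3 (pH 8.6), rt; used crude
Reagents that add atoms: none
Why: Oxoammonium-mediated (TEMPO) oxidation, selective for the primary alcohol of the 1,2-diol for steric reasons; the α-hydroxy aldehyde is used at once to limit dimerisation and epimerisation at C13.

**Step 6**
Reactants: 10 hex-1-en-5-yne
Product: 13 (3E)-4-methylocta-3,7-dien-1-ol, via alkenylalane 11 (not isolated), via lithium alanate 12 (not isolated)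
Conditions: Me3Al, Cp2ZrCl2 (20 mol%), CH2Cl2, rt; n-BuLi, THF, −78 °C; oxirane, −78 °C to rt; 1 M HCl
Reagents that add atoms: trimethylaluminium, C[Al](C)C; oxirane, C1CO1
Why: Negishi carboalumination (zirconium-catalysed syn addition of Me–Al across the terminal alkyne) fixes the (E)-trisubstituted olefin that becomes C3=C4, and the derived alanate opens oxirane with retention of olefin geometry; the monosubstituted alkene should not react under these conditions.

**Step 7**
Reactants: 13 (3E)-4-methylocta-3,7-dien-1-ol
Product: 14 (3E)-4-methylocta-3,7-dienal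
Conditions: Dess–Martin periodinane, NaHCO3, CH2Cl2, 0 °C; used crude
Reagents that add atoms: none
Why: Dess–Martin oxidation under buffered, non-basic conditions should give the β,γ-unsaturated aldehyde without migration of the olefin into conjugation.

**Step 8**
Reactants: 14 (3E)-4-methylocta-3,7-dienal; 15 methyl prop-2-ynoate
Product: 17 methyl (5E)-3-hydroxy-6-methyl-2-methylidenedeca-5,9-dienoate, via α-aluminoacrylate 16 (not isolated)
Conditions: 15, DIBAL-H (iBu2AlH), HMPA, THF, 0 °C; then 14, 0 °C to rt; potassium sodium tartrate (aq.)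
Reagents that add atoms: none
Why: Hydroalumination–aldol sequence (vinylalumination, an aluminium-mediated Morita–Baylis–Hillman equivalent); the DIBAL-H–HMPA complex adds hydride 1,4 to the ynoate and the α-aluminoacrylate adds to the aldehyde under non-basic conditions, the carbinol centre being formed racemic and removed in step 9.

**Step 9**
Reactants: 17 methyl (5E)-3-hydroxy-6-methyl-2-methylidenedeca-5,9-dienoate
Product: 18 methyl (2Z,5E)-2-(bromomethyl)-6-methyldeca-2,5,9-trienoate
Conditions: PBr3, Et2O, −10 to 0 °C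
Reagents that add atoms: phosphorus tribromide, BrP(Br)Br
Why: Bromination of the Morita–Baylis–Hillman-type alcohol with allylic transposition (SN2′), which should give the conjugated primary bromide with the thermodynamically preferred 2Z geometry.

**Step 10**
Reactants: 9 (2R,3S)-2-hydroxy-3,7-dimethyloct-7-enal; 18 methyl (2Z,5E)-2-(bromomethyl)-6-methyldeca-2,5,9-trienoate
Product: 21 (4S,5R)-5-[(1R,2S)-1-hydroxy-2,6-dimethylhept-6-en-1-yl]-4-[(2E)-3-methylhepta-2,6-dien-1-yl]-3-methylideneoxolan-2-one, via allylindium reagent 19 (not isolated), via hydroxy ester 20 (not isolated)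
Conditions: In powder, THF/H2O (1:1), rt; then p-TsOH (cat.), CH2Cl2, rt
Reagents that add atoms: none
Why: Indium-mediated Barbier allylation followed by lactonisation; the γ-substituted 2-(methoxycarbonyl)allylindium reacts at its γ-carbon through a chair-like six-membered transition state to give the syn C1/C14 relationship (cis-lactone), the free C13 hydroxyl chelates indium with the aldehyde oxygen so that attack anti to the C12 branch gives the 13,14-syn diol, and acid closes the five-membered lactone on O14.

**Step 11**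
Reactants: 21 (4S,5R)-5-[(1R,2S)-1-hydroxy-2,6-dimethylhept-6-en-1-yl]-4-[(2E)-3-methylhepta-2,6-dien-1-yl]-3-methylideneoxolan-2-one
Product: 22 (4S,5R)-4-{[(2R,3R)-3-(but-3-en-1-yl)-3-methyloxiran-2-yl]methyl}-5-[(1R,2S)-1-hydroxy-2,6-dimethylhept-6-en-1-yl]-3-methylideneoxolan-2-one
Conditions: D-fructose-derived Shi ketone (30 mol%), Oxone (2KHSO5·KHSO4·K2SO4), K2CO3, Bu4NHSO4 (cat.), MeCN/dimethoxymethane/aq. Na2B4O7 buffer (pH 10.5), 0 °C
Reagents that add atoms: potassium peroxymonosulfate, [K+].[O-]S(=O)(=O)OO
Why: Shi epoxidation; the chiral dioxirane should react with the electron-rich trisubstituted C3=C4 olefin much faster than with the 1,1-disubstituted, monosubstituted and conjugated olefins, and its spiro transition state sets C3 and C4 (3R,4R) under reagent control.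

**Step 12**
Reactants: 22 (4S,5R)-4-{[(2R,3R)-3-(but-3-en-1-yl)-3-methyloxiran-2-yl]methyl}-5-[(1R,2S)-1-hydroxy-2,6-dimethylhept-6-en-1-yl]-3-methylideneoxolan-2-one
Product: 23 (1R,2S)-1-[(2R,3S)-3-{[(2R,3R)-3-(but-3-en-1-yl)-3-methyloxiran-2-yl]methyl}-4-methylidene-5-oxooxolan-2-yl]-2,6-dimethylhept-6-en-1-yl acetate
Conditions: Ac2O, pyridine, DMAP (cat.), CH2Cl2, 0 °C to rt
Reagents that add atoms: acetic anhydride, CC(=O)OC(C)=O
Why: DMAP-catalysed acylation of the secondary C13 alcohol; the epoxide and the α-methylene lactone should tolerate these mild conditions and no stereocentre is touched.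

**Step 13**
Reactants: 23 (1R,2S)-1-[(2R,3S)-3-{[(2R,3R)-3-(but-3-en-1-yl)-3-methyloxiran-2-yl]methyl}-4-methylidene-5-oxooxolan-2-yl]-2,6-dimethylhept-6-en-1-yl acetate
Product: 24 eupalmerin acetate
Conditions: second-generation Grubbs catalyst (10 mol%), 1,4-benzoquinone (20 mol%), toluene (1 mM), 80 °C, argon sparge
Reagents that add atoms: none
Why: Olefin metathesis by the Chauvin mechanism: the ruthenium alkylidene loads on the monosubstituted C7 vinyl group, the new carbene undergoes intramolecular [2+2] cycloaddition with the 1,1-disubstituted C8 olefin, and cycloreversion expels ethene, whose loss drives the reaction. The closest known reaction type is macrocyclic ring-closing metathesis to trisubstituted cycloalkenes in terpenoid and macrolide synthesis. The fourteen-membered carbocycle is closed end-to-end by formation of the C7=C8 double bond between the two chain termini, and no smaller ring is formed on the way. The only new stereo-element is the olefin geometry: the 7E isomer should be favoured because the ruthenacyclobutane with the C6 and C9 ring branches trans is less congested and because the E-cycloalkene, held by the cis-fused lactone and the trans epoxide, should be the less strained ring; this geometry is the weak point of the step. The step needs chemoselectivity over the exocyclic α-methylene (electron-poor, 1,1-disubstituted, and able to cyclise only to a strained eight-membered ring), tolerance of epoxide and acetate (both inert to the catalyst), and suppression of oligomers, which high dilution secures.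

**Compound list**
1 | 5-bromo-2-methylpent-1-ene | C=C(C)CCCBr | starting material
2 | methyl (E)-but-2-enoate | C/C=C/C(=O)OC | starting material
3 | (4-methylpent-4-en-1-yl)magnesium bromide | C=C(C)CCC[Mg]Br | intermediate (not isolated)
4 | methyl (3S)-3,7-dimethyloct-7-enoate | COC(=O)C[C@@H](C)CCCC(C)=C | intermediate
5 | (3S)-3,7-dimethyloct-7-enal | O=CC[C@@H](C)CCCC(C)=C | intermediate
6 | (2R,3S)-3,7-dimethyl-2-[(phenylamino)oxy]oct-7-enal | O=C[C@H](ONc1ccccc1)[C@@H](C)CCCC(C)=C | intermediate (not isolated)
7 | (2R,3S)-3,7-dimethyl-2-[(phenylamino)oxy]oct-7-en-1-ol | OC[C@H](ONc1ccccc1)[C@@H](C)CCCC(C)=C | intermediate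
8 | (2R,3S)-3,7-dimethyloct-7-ene-1,2-diol | OC[C@H](O)[C@@H](C)CCCC(C)=C | intermediate
9 | (2R,3S)-2-hydroxy-3,7-dimethyloct-7-enal | O=C[C@H](O)[C@@H](C)CCCC(C)=C | intermediate
10 | hex-1-en-5-yne | C=CCCC#C | starting material
11 | dimethyl[(1E)-2-methylhexa-1,5-dien-1-yl]alumane | C=CCC/C(C)=C/[Al](C)C | intermediate (not isolated)
12 | lithium butyldimethyl[(1E)-2-methylhexa-1,5-dien-1-yl]aluminate | [Li+].C=CCC/C(C)=C/[Al-](C)(C)CCCC | intermediate (not isolated)
13 | (3E)-4-methylocta-3,7-dien-1-ol | C=CCC/C(C)=C/CCO | intermediate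
14 | (3E)-4-methylocta-3,7-dienal | C=CCC/C(C)=C/CC=O | intermediate
15 | methyl prop-2-ynoate | C#CC(=O)OC | starting material
16 | methyl 2-[bis(2-methylpropyl)alumanyl]prop-2-enoate | C=C([Al](CC(C)C)CC(C)C)C(=O)OC | intermediate (not isolated)
17 | methyl (5E)-3-hydroxy-6-methyl-2-methylidenedeca-5,9-dienoate (racemic at C3) | C=CCC/C(C)=C/CC(O)C(=C)C(=O)OC | intermediate
18 | methyl (2Z,5E)-2-(bromomethyl)-6-methyldeca-2,5,9-trienoate | C=CCC/C(C)=C/C/C=C(\CBr)C(=O)OC | intermediate
19 | methyl (2Z,5E)-2-[(dibromoindiganyl)methyl]-6-methyldeca-2,5,9-trienoate (drawn for the allylindium sesquibromide) | C=CCC/C(C)=C/C/C=C(\C[In](Br)Br)C(=O)OC | intermediate (not isolated)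
20 | methyl (3S,4R,5R,6S)-4,5-dihydroxy-6,10-dimethyl-2-methylidene-3-[(2E)-3-methylhepta-2,6-dien-1-yl]undec-10-enoate | C=C(C(=O)OC)[C@H](C/C=C(C)/CCC=C)[C@@H](O)[C@H](O)[C@@H](C)CCCC(C)=C | intermediate (not isolated)
21 | (4S,5R)-5-[(1R,2S)-1-hydroxy-2,6-dimethylhept-6-en-1-yl]-4-[(2E)-3-methylhepta-2,6-dien-1-yl]-3-methylideneoxolan-2-one | C=C1C(=O)O[C@@H]([C@H](O)[C@@H](C)CCCC(C)=C)[C@H]1C/C=C(C)/CCC=C | intermediate
22 | (4S,5R)-4-{[(2R,3R)-3-(but-3-en-1-yl)-3-methyloxiran-2-yl]methyl}-5-[(1R,2S)-1-hydroxy-2,6-dimethylhept-6-en-1-yl]-3-methylideneoxolan-2-one | C=C1C(=O)O[C@@H]([C@H](O)[C@@H](C)CCCC(C)=C)[C@H]1C[C@H]2O[C@]2(C)CCC=C | intermediate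
23 | (1R,2S)-1-[(2R,3S)-3-{[(2R,3R)-3-(but-3-en-1-yl)-3-methyloxiran-2-yl]methyl}-4-methylidene-5-oxooxolan-2-yl]-2,6-dimethylhept-6-en-1-yl acetate | C=C1C(=O)O[C@@H]([C@H](OC(C)=O)[C@@H](C)CCCC(C)=C)[C@H]1C[C@H]2O[C@]2(C)CCC=C | intermediate
24 | eupalmerin acetate (1S,3R,4R,7E,12S,13R,14R) | C=C1C(=O)O[C@H]2[C@H](OC(C)=O)[C@@H](C)CCC/C(C)=C/CC[C@@]3(C)O[C@@H]3C[C@@H]12 | target

**Count.** Total: 13 steps. Longest linear sequence: 9 steps (steps 1–5, then 10–13).

**Steps most likely to fail**

Step 13 (ring-closing metathesis). The ring closure may deliver the 7Z macrocycle or E/Z mixtures, and the propagating carbene may be diverted by the exocyclic α-methylene (cross-metathesis, chelated enoate carbene) so that oligomers form. The fallback sets out from 23 and returns at 24. The exocyclic methylene would be masked by conjugate addition of dimethylamine (Me2NH, THF, rt) to give the β-amino lactone F1. As its camphorsulfonate salt this carries only the two olefins meant to react and tolerates forcing, equilibrating conditions (second-generation Hoveyda–Grubbs catalyst, toluene, 100 °C), which should funnel the mixture to the more stable E-cycloalkene, the macrocyclic amine F2. Exhaustive methylation (MeI) and mild base (NaHCO3) would then regenerate the α-methylene lactone by elimination and give 24.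

Step 10 (indium allylation–lactonisation). Chelation may be incomplete in water, so that facial selectivity at C14 is lost; the syn simple diastereoselectivity may erode; and the unprotected α-hydroxy aldehyde may dimerise or epimerise before it reacts. The fallback sets out from 8 and 18 and returns at 21; it also bypasses step 5. Diol 8 would be converted with 4-methoxybenzaldehyde dimethyl acetal (PPTS, CH2Cl2) into the 4-methoxybenzylidene acetal F3. DIBAL-H would open it at the less hindered oxygen to the secondary PMB ether F4, and Dess–Martin oxidation would give the stable, monomeric α-alkoxy aldehyde F5. Bromide 18 would be converted with Zn dust in THF into the allylzinc bromide F6 and added to the aldehyde precomplexed with MgBr2·OEt2 (CH2Cl2, −78 °C). The rigid five-membered magnesium chelate should enforce 13,14-syn addition in an aprotic medium and give the hydroxy ester F7, which would be lactonised (p-TsOH) to the PMB-protected lactone F8. DDQ (CH2Cl2/H2O) would then remove the PMB group and give 21.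

Step 8 (vinylalumination–aldol). The β,γ-unsaturated aldehyde may enolise or slip into conjugation on the Lewis-acidic aluminium reagent, and the aluminoacrylate may oligomerise or be over-reduced before it is trapped. The fallback sets out from alanate 12 and methyl prop-2-ynoate 15, returns at 18, and avoids the aldehyde altogether. The alanate would be quenched with paraformaldehyde instead of oxirane to give (2E)-3-methylhepta-2,6-dien-1-ol F9. Appel bromination (CBr4, PPh3) would give (2E)-1-bromo-3-methylhepta-2,6-diene F10, and copper-mediated coupling with 15 (CuI (10 mol%), NaI, K2CO3, DMF) would give the skipped enynoate methyl (5E)-6-methyldeca-5,9-dien-2-ynoate F11. Hydroalumination (DIBAL-H, HMPA, THF, 0 °C) would give the α-aluminoenoate F12, trapped with monomeric formaldehyde as the hydroxymethyl enoate F13. PBr3 would give the 2E bromide F14, which bromide ion (LiBr, acetone) should equilibrate through reversible SN2′ exchange to the more stable 2Z isomer 18.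

**Further compounds**
F1 | step 13 | (1R,2S)-1-[(2R,3S)-3-{[(2R,3R)-3-(but-3-en-1-yl)-3-methyloxiran-2-yl]methyl}-4-[(dimethylamino)methyl]-5-oxooxolan-2-yl]-2,6-dimethylhept-6-en-1-yl acetate (epimers at the amine-bearing ring carbon) | CN(C)CC1C(=O)O[C@@H]([C@H](OC(C)=O)[C@@H](C)CCCC(C)=C)[C@H]1C[C@H]2O[C@]2(C)CCC=C
F2 | step 13 | 17-(dimethylamino)-15,17-dihydroeupalmerin acetate (epimers at C15) | CN(C)CC1C(=O)O[C@H]2[C@H](OC(C)=O)[C@@H](C)CCC/C(C)=C/CC[C@@]3(C)O[C@@H]3C[C@@H]12
F3 | step 10 | (4R)-2-(4-methoxyphenyl)-4-[(2S)-6-methylhept-6-en-2-yl]-1,3-dioxolane (acetal epimers) | COc1ccc(cc1)C1OC[C@H](O1)[C@@H](C)CCCC(C)=C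
F4 | step 10 | (2R,3S)-2-[(4-methoxyphenyl)methoxy]-3,7-dimethyloct-7-en-1-ol | OC[C@H](OCc1ccc(OC)cc1)[C@@H](C)CCCC(C)=C
F5 | step 10 | (2R,3S)-2-[(4-methoxyphenyl)methoxy]-3,7-dimethyloct-7-enal | O=C[C@H](OCc1ccc(OC)cc1)[C@@H](C)CCCC(C)=C
F6 | step 10 | methyl (2Z,5E)-2-[(bromozincio)methyl]-6-methyldeca-2,5,9-trienoate | C=CCC/C(C)=C/C/C=C(\C[Zn]Br)C(=O)OC
F7 | step 10 | methyl (3S,4R,5R,6S)-4-hydroxy-5-[(4-methoxyphenyl)methoxy]-6,10-dimethyl-2-methylidene-3-[(2E)-3-methylhepta-2,6-dien-1-yl]undec-10-enoate | C=C(C(=O)OC)[C@H](C/C=C(C)/CCC=C)[C@@H](O)[C@H](OCc1ccc(OC)cc1)[C@@H](C)CCCC(C)=C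
F8 | step 10 | (4S,5R)-5-{(1R,2S)-1-[(4-methoxyphenyl)methoxy]-2,6-dimethylhept-6-en-1-yl}-4-[(2E)-3-methylhepta-2,6-dien-1-yl]-3-methylideneoxolan-2-one | C=C1C(=O)O[C@@H]([C@H](OCc2ccc(OC)cc2)[C@@H](C)CCCC(C)=C)[C@H]1C/C=C(C)/CCC=C
F9 | step 8 | (2E)-3-methylhepta-2,6-dien-1-ol | C=CCC/C(C)=C/CO
F10 | step 8 | (2E)-1-bromo-3-methylhepta-2,6-diene | C=CCC/C(C)=C/CBr
F11 | step 8 | methyl (5E)-6-methyldeca-5,9-dien-2-ynoate | C=CCC/C(C)=C/CC#CC(=O)OC
F12 | step 8 | methyl (2E,5E)-2-[bis(2-methylpropyl)alumanyl]-6-methyldeca-2,5,9-trienoate | C=CCC/C(C)=C/C/C=C(/[Al](CC(C)C)CC(C)C)C(=O)OC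
F13 | step 8 | methyl (2Z,5E)-2-(hydroxymethyl)-6-methyldeca-2,5,9-trienoate | C=CCC/C(C)=C/C/C=C(/CO)C(=O)OC
F14 | step 8 | methyl (2E,5E)-2-(bromomethyl)-6-methyldeca-2,5,9-trienoate | C=CCC/C(C)=C/C/C=C(/CBr)C(=O)OC
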